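**Plan**

- Retrosynthesis: cut the C6 vanillate ester, take the C8=C14 methylene back to a C8 ketone and the C9–O bond back to a C8 enone, then cut C9=C10 of the seven-membered ring (metathesis), then C8–C9, C4–isopropyl, C5–C6 and C1–C10 on a cyclopentanone.
- Enabling feature: in the ring C1/C5–C10, C10 carries only hydrogens and lies between quaternary C1 and oxygenated C9, which adjoins C8. C9=C10 can therefore be an alkene built from a C1 vinyl group and a C8 vinyl ketone; the enone then supplies the C9 hydroxyl and the C8 methylene.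
- Forward: the five-membered ring is bought as 3-methylcyclopentenone. Conjugate addition/aldol attaches C10 and the C6–C8 chain, isopropyl addition completes C4, and vinyl addition/oxidation gives the vinyl ketone. The seven-membered ring is closed by metathesis, followed by C9 oxygenation, methylenation and esterification.
- Stereochemistry: C1 from the chiral copper–carbene catalyst; C5 and C6 from the aldol (anti to the silylvinyl group, closed transition state); C4 by addition anti to the C5 side chain; C9 by oxygen capture anti to the angular methyl.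

Key step: step 10

Assumption: atoms carry daucane numbers (ring atoms C1–C10, C14 the exocyclic methylene carbon, β = face of the C1 methyl), and the antipode of the chiral carbene ligand is taken that adds the alkenyl group to the face of 1 leading to the 1R centre of the target.

**Route**

Step 1
Reactants: 1 3-methylcyclopent-2-en-1-one; 2 ethynyltrimethylsilane; 3 3-[(tert-butyldimethylsilyl)oxy]propanal
Product: 6 aldol adduct (2S,3S)-2-[(1S)-3-(TBSO)-1-hydroxypropyl]-3-methyl-3-[1-(trimethylsilyl)ethenyl]cyclopentan-1-one, via alane 4 (not isolated), via aluminium enolate 5 (not isolated)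
Conditions: 2, i-Bu2AlH, hexanes/THF, 55 °C; then 1, Cu(OTf)2 (5 mol %), chiral sulfonate-bearing imidazolinium salt as carbene precursor (5 mol %), THF, −78 → −30 °C; then 3, −78 °C; aq. potassium sodium tartrate
Reagents that add atoms: none
Why: Copper–carbene-catalysed asymmetric conjugate addition of the α-silylvinylalane sets the quaternary C1 under catalyst control, and the regiodefined (E)-aluminium enolate should then add to the aldehyde through a closed Zimmerman–Traxler transition state on the face opposite the bulky silylvinyl group, giving the C5 side chain cis to the methyl group and the anti aldol (6S) carbinol.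

Step 2
Reactants: 6 aldol adduct
Product: 7 keto diol (2S,3R)-2-[(1S)-1,3-dihydroxypropyl]-3-ethenyl-3-methylcyclopentan-1-one
Conditions: TFA, CH2Cl2, H2O (5 equiv), 0 °C → rt; then aq. NaHCO3/MeOH
Reagents that add atoms: none
Why: Acid-mediated ipso-protodesilylation of the vinylsilane through the β-silyl cation should leave the plain vinyl group, while the same acid hydrolyses the primary silyl ether as wanted for the next step; no stereocentre is touched and the short exposure at or below room temperature should spare the aldol unit from dehydration.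

Step 3
Reactants: 7 keto diol
Product: 8 p-methoxybenzylidene acetal (2S,3R)-3-ethenyl-2-[(2S,4S)-2-(4-methoxyphenyl)-1,3-dioxan-4-yl]-3-methylcyclopentan-1-one
Conditions: 4-MeOC6H4CH(OMe)2, PPTS (cat.), 4 Å molecular sieves, CH2Cl2, rt
Reagents that add atoms: 4-methoxybenzaldehyde dimethyl acetal, COc1ccc(C(OC)OC)cc1
Why: Acid-catalysed transacetalisation under thermodynamic control should tie the 1,3-diol into the six-membered dioxane with aryl and cyclopentyl groups both equatorial (cis), so the new acetal centre is set by equilibration while the hindered ketone stays free.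

Step 4
Reactants: 8 p-methoxybenzylidene acetal
Product: 9 tertiary alcohol (1R,2S,3R)-3-ethenyl-2-[(2S,4S)-2-(4-methoxyphenyl)-1,3-dioxan-4-yl]-3-methyl-1-(propan-2-yl)cyclopentan-1-ol
Conditions: i-PrMgCl, CeCl3, THF, −78 → 0 °C; H2O
Reagents that add atoms: isopropylmagnesium chloride, CC(C)[Mg]Cl
Why: Organocerium (Imamoto) addition suppresses enolisation and β-hydride reduction of the hindered β-alkoxy ketone, and the isopropyl group should attack the C4 carbonyl on the face opposite the adjacent C5 dioxanyl substituent, placing the hydroxyl cis to that substituent (4R).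

Step 5
Reactants: 9 tertiary alcohol
Product: 10 triethylsilyl ether of 9
Conditions: Et3SiOTf, 2,6-lutidine, CH2Cl2, −78 → −20 °C
Reagents that add atoms: triethylsilyl trifluoromethanesulfonate, CC[Si](CC)(CC)OS(=O)(=O)C(F)(F)F
Why: Silyl triflate with a hindered pyridine base is the standard silylation of a tertiary alcohol, the low temperature keeps the benzylidene acetal intact, and the ether later prevents hemiketal formation between the C4 oxygen and the C8 carbonyl.

Step 6
Reactants: 10 triethylsilyl ether
Product: 11 primary C8 alcohol with C6 PMB ether (cyclopentane: C1 methyl β and vinyl α; C4 isopropyl α and OTES β; C5 chain CH(OPMB)CH2CH2OH β; 1R,4R,5S,6S)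
Conditions: i-Bu2AlH, CH2Cl2, −78 → 0 °C; aq. potassium sodium tartrate
Reagents that add atoms: none
Why: In this regioselective reductive opening of a p-methoxybenzylidene acetal the aluminium hydride coordinates the less hindered primary oxygen and delivers hydride to the oxocarbenium ion, so the PMB group should stay on the hindered C6 oxygen and the C8 alcohol is released.

Step 7
Reactants: 11 primary alcohol
Product: 12 C8 aldehyde (chain CH(OPMB)CH2CHO; otherwise as 11)
Conditions: Dess–Martin periodinane, CH2Cl2, 0 °C → rt
Reagents that add atoms: none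
Why: Dess–Martin oxidation converts the primary alcohol into the aldehyde under near-neutral conditions that leave the PMB ether, the tertiary silyl ether and the vinyl group untouched and should not trigger β-elimination of the C6 alkoxy group.

Step 8
Reactants: 12 aldehyde
Product: 13 allylic alcohol (chain CH(OPMB)CH2CH(OH)CH=CH2; both C8 epimers)
Conditions: CH2=CHMgBr, THF, −78 °C; H2O
Reagents that add atoms: vinylmagnesium bromide, C=C[Mg]Br
Why: Grignard 1,2-addition to the aldehyde at low temperature installs C9 and its terminal carbon, and the configuration of the new C8 carbinol is irrelevant because it is oxidised in the next step.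

Step 9
Reactants: 13 allylic alcohol
Product: 14 vinyl ketone (cyclopentane with C1 vinyl and C5 chain CH(OPMB)CH2C(=O)CH=CH2; 1R,4R,5S,6S)
Conditions: Dess–Martin periodinane, CH2Cl2, 0 °C → rt
Reagents that add atoms: none
Why: Dess–Martin oxidation of the allylic alcohol gives the vinyl ketone under non-basic conditions, which avoids conjugate addition to or polymerisation of the enone.

Step 10
Reactants: 14 vinyl ketone
Product: 15 bicyclic enone (trans-fused 14-nordauc-9-en-8-one with 6α-OPMB and 4β-OTES; 1R,4R,5S,6S)
Conditions: second-generation Grubbs catalyst (H2IMes)(PCy3)Cl2Ru=CHPh (10 mol %), CH2Cl2 (0.003 M), 40 °C, argon sparge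
Reagents that add atoms: none
Why: The ruthenium benzylidene first exchanges with one terminal alkene (most likely the C1 vinyl, the enone being electron-poor), the new alkylidene undergoes intramolecular [2+2] cycloaddition with the other alkene, and the ruthenacyclobutane fragments to the ring alkene and Ru=CH2, the two terminal carbons leaving as ethylene. The closest known reaction type is ring-closing metathesis of a vinyl ketone with a vinyl group on a quaternary carbon to give a cycloheptenone. The seven-membered ring closes by joining C9 and C10, the two arms being held on the adjacent ring carbons C1 and C5, and a ring of this size can hold only a (Z)-alkene. No stereocentre is created; the trans arrangement of the two arms on the cyclopentane already encodes the trans ring fusion. The step needs cyclisation to win over intermolecular cross-metathesis, which high dilution, removal of ethylene and the poor cross-metathesis reactivity of both alkenes should secure. The C4 silyl ether keeps the C4 oxygen from masking the C8 carbonyl as a hemiketal.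

Step 11
Reactants: 15 bicyclic enone
Product: 17 α-hydroxy ketone (9α-hydroxy-8-ketone; 1R,4R,5S,6S,9S), via C9 hydroperoxide 16 (not isolated)
Conditions: Mn(dpm)3 (10 mol %, dpm = dipivaloylmethanate), PhSiH3, O2 (1 atm), i-PrOH/CH2Cl2, 0 °C; then P(OEt)3
Reagents that add atoms: dioxygen, O=O
Why: In this Mukaiyama-type reductive α-hydroxylation the manganese hydride transfers a hydrogen atom to the β-carbon C10, the C9 α-keto radical should capture dioxygen on the α face away from the axial C1 methyl group, and the phosphite reduces the hydroperoxide, so oxygen enters only at C9 with the 9S configuration.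

Step 12
Reactants: 17 α-hydroxy ketone
Product: 18 C9 triethylsilyl ether of 17
Conditions: Et3SiCl, imidazole, DMAP (cat.), DMF, 0 °C → rt
Reagents that add atoms: chlorotriethylsilane, CC[Si](Cl)(CC)CC
Why: Silylation of the secondary α-hydroxy ketone with a silyl chloride and imidazole is mild enough not to epimerise C9 or eliminate the C6 alkoxy group, and the ether blocks C9 during methylenation and the later acylation.

Step 13
Reactants: 18 silyloxy ketone
Product: 19 exocyclic methylene compound (8(14)-ene with 6α-OPMB, 4β-OTES, 9α-OTES)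
Conditions: Cp2TiMe2, toluene/THF, 70 °C, dark
Reagents that add atoms: dimethyltitanocene (Petasis reagent), C[Ti](C)(C1C=CC=C1)C1C=CC=C1
Why: Petasis methylenation through Cp2Ti=CH2 and an oxatitanacyclobutane is non-basic, so the ketone flanked by a β-alkoxy and an α-silyloxy group should give the exocyclic methylene without elimination or epimerisation at C9.

Step 14
Reactants: 19 PMB ether
Product: 20 C6 alcohol (6α-OH, 4β-OTES, 9α-OTES, 8(14)-ene)
Conditions: DDQ, CH2Cl2/pH 7 phosphate buffer, 0 °C
Reagents that add atoms: none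
Why: DDQ cleaves the PMB ether oxidatively through the benzylic oxocarbenium ion and its hydrolysis, and the silyl ethers and the isolated 1,1-disubstituted alkene are inert under the buffered conditions.

Step 15
Reactants: 21 vanillic acid
Product: 23 4-[(tert-butyldimethylsilyl)oxy]-3-methoxybenzoic acid, via bis-silylated vanillate 22 (not isolated)
Conditions: TBSCl (2.5 equiv), imidazole, DMF, rt; then AcOH/THF/H2O, rt
Reagents that add atoms: tert-butyldimethylsilyl chloride, CC(C)(C)[Si](C)(C)Cl
Why: Silylation of both acidic hydroxyl groups followed by selective hydrolysis of the much more labile silyl ester leaves the phenol masked as its TBS ether and frees the carboxylic acid.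

Step 16
Reactants: 20 C6 alcohol; 23 protected vanillic acid
Product: 25 silyl-protected C6 vanillate, via mixed anhydride 24 (not isolated)
Conditions: 23, 2,4,6-Cl3C6H2COCl, Et3N, THF, rt; then 20, DMAP, toluene, rt → 40 °C
Reagents that add atoms: none
Why: In the Yamaguchi esterification DMAP attacks the mixed anhydride at the less hindered vanilloyl carbonyl and the acylpyridinium acylates the only free hydroxyl group, the secondary C6 alcohol, with retention of configuration.

Step 17
Reactants: 25 protected ester
Product: 26 target (1R,4R,5S,6S,9S)-4,9-dihydroxydauc-8(14)-en-6-yl 4-hydroxy-3-methoxybenzoate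
Conditions: HF·pyridine, pyridine, THF, 0 °C → rt
Reagents that add atoms: none
Why: Fluoride-driven cleavage of the three silicon–oxygen bonds (aryl TBS, secondary and tertiary TES) under buffered conditions should leave the ester, the allylic alcohol and the tertiary alcohol intact.

**Compound list**

1 | 3-methylcyclopent-2-en-1-one | CC1=CC(=O)CC1 | starting material
2 | ethynyltrimethylsilane | C#C[Si](C)(C)C | starting material
3 | 3-[(tert-butyldimethylsilyl)oxy]propanal | O=CCCO[Si](C)(C)C(C)(C)C | starting material
4 | diisobutyl[1-(trimethylsilyl)ethenyl]alane | C=C([Si](C)(C)C)[Al](CC(C)C)CC(C)C | intermediate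
5 | diisobutylaluminium (3S)-3-methyl-3-[1-(trimethylsilyl)ethenyl]cyclopent-1-en-1-olate | C=C([Si](C)(C)C)[C@@]1(C)CCC(O[Al](CC(C)C)CC(C)C)=C1 | intermediate
6 | (2S,3S)-2-[(1S)-3-[(tert-butyldimethylsilyl)oxy]-1-hydroxypropyl]-3-methyl-3-[1-(trimethylsilyl)ethenyl]cyclopentan-1-one | CC(C)(C)[Si](C)(C)OCC[C@H](O)[C@@H]1[C@](C)(CCC1=O)C(=C)[Si](C)(C)C | intermediate
7 | (2S,3R)-2-[(1S)-1,3-dihydroxypropyl]-3-ethenyl-3-methylcyclopentan-1-one | OCC[C@H](O)[C@@H]1[C@](C)(CCC1=O)C=C | intermediate
8 | (2S,3R)-3-ethenyl-2-[(2S,4S)-2-(4-methoxyphenyl)-1,3-dioxan-4-yl]-3-methylcyclopentan-1-one | COc1ccc(cc1)[C@H]2OCC[C@H](O2)[C@@H]3[C@](C)(CCC3=O)C=C | intermediate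
9 | (1R,2S,3R)-3-ethenyl-2-[(2S,4S)-2-(4-methoxyphenyl)-1,3-dioxan-4-yl]-3-methyl-1-(propan-2-yl)cyclopentan-1-ol | COc1ccc(cc1)[C@H]2OCC[C@H](O2)[C@@H]3[C@](C)(CC[C@@]3(O)C(C)C)C=C | intermediate
10 | triethylsilyl ether of 9 at the tertiary C4 oxygen | COc1ccc(cc1)[C@H]2OCC[C@H](O2)[C@@H]3[C@](C)(CC[C@@]3(O[Si](CC)(CC)CC)C(C)C)C=C | intermediate
11 | (3S)-3-[(4-methoxybenzyl)oxy]-3-[(1S,2R,5R)-2-ethenyl-2-methyl-5-(propan-2-yl)-5-(triethylsilyloxy)cyclopentyl]propan-1-ol | OCC[C@H](OCc1ccc(OC)cc1)[C@@H]2[C@](C)(CC[C@@]2(O[Si](CC)(CC)CC)C(C)C)C=C | intermediate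
12 | C8 aldehyde corresponding to 11 (propanal; daucane locants 1R,4R,5S,6S) | O=CC[C@H](OCc1ccc(OC)cc1)[C@@H]2[C@](C)(CC[C@@]2(O[Si](CC)(CC)CC)C(C)C)C=C | intermediate
13 | allylic alcohol, 5-substituted pent-1-en-3-ol chain (C8 epimers; 1R,4R,5S,6S) | C=CC(O)C[C@H](OCc1ccc(OC)cc1)[C@@H]2[C@](C)(CC[C@@]2(O[Si](CC)(CC)CC)C(C)C)C=C | intermediate
14 | vinyl ketone, 5-substituted pent-1-en-3-one chain on the C1-vinyl cyclopentane (1R,4R,5S,6S) | C=CC(=O)C[C@H](OCc1ccc(OC)cc1)[C@@H]2[C@](C)(CC[C@@]2(O[Si](CC)(CC)CC)C(C)C)C=C | intermediate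
15 | (1R,4R,5S,6S)-6-[(4-methoxybenzyl)oxy]-4-(triethylsilyloxy)-14-nordauc-9-en-8-one (trans-fused) | C1=CC(=O)C[C@H](OCc3ccc(OC)cc3)[C@@H]2[C@]1(C)CC[C@@]2(O[Si](CC)(CC)CC)C(C)C | intermediate
16 | 9α-hydroperoxy-8-ketone derived from 15 (9S) | O=C1C[C@H](OCc3ccc(OC)cc3)[C@@H]2[C@](C)(CC[C@@]2(O[Si](CC)(CC)CC)C(C)C)C[C@@H]1OO | intermediate
17 | (1R,4R,5S,6S,9S)-9-hydroxy-6-[(4-methoxybenzyl)oxy]-4-(triethylsilyloxy)-14-nordaucan-8-one | O=C1C[C@H](OCc3ccc(OC)cc3)[C@@H]2[C@](C)(CC[C@@]2(O[Si](CC)(CC)CC)C(C)C)C[C@@H]1O | intermediate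
18 | C9 triethylsilyl ether of 17 | O=C1C[C@H](OCc3ccc(OC)cc3)[C@@H]2[C@](C)(CC[C@@]2(O[Si](CC)(CC)CC)C(C)C)C[C@@H]1O[Si](CC)(CC)CC | intermediate
19 | (1R,4R,5S,6S,9S)-6-[(4-methoxybenzyl)oxy]-4,9-bis(triethylsilyloxy)dauc-8(14)-ene | C=C1C[C@H](OCc3ccc(OC)cc3)[C@@H]2[C@](C)(CC[C@@]2(O[Si](CC)(CC)CC)C(C)C)C[C@@H]1O[Si](CC)(CC)CC | intermediate
20 | (1R,4R,5S,6S,9S)-4,9-bis(triethylsilyloxy)dauc-8(14)-en-6-ol | C=C1C[C@H](O)[C@@H]2[C@](C)(CC[C@@]2(O[Si](CC)(CC)CC)C(C)C)C[C@@H]1O[Si](CC)(CC)CC | intermediate
21 | vanillic acid (4-hydroxy-3-methoxybenzoic acid) | COc1cc(C(=O)O)ccc1O | starting material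
22 | tert-butyldimethylsilyl 4-[(tert-butyldimethylsilyl)oxy]-3-methoxybenzoate | COc1cc(C(=O)O[Si](C)(C)C(C)(C)C)ccc1O[Si](C)(C)C(C)(C)C | intermediate
23 | 4-[(tert-butyldimethylsilyl)oxy]-3-methoxybenzoic acid | COc1cc(C(=O)O)ccc1O[Si](C)(C)C(C)(C)C | intermediate
24 | 4-[(tert-butyldimethylsilyl)oxy]-3-methoxybenzoic 2,4,6-trichlorobenzoic anhydride | COc1cc(C(=O)OC(=O)c2c(Cl)cc(Cl)cc2Cl)ccc1O[Si](C)(C)C(C)(C)C | intermediate
25 | (1R,4R,5S,6S,9S)-4,9-bis(triethylsilyloxy)dauc-8(14)-en-6-yl 4-[(tert-butyldimethylsilyl)oxy]-3-methoxybenzoate | C=C1C[C@H](OC(=O)c3ccc(O[Si](C)(C)C(C)(C)C)c(OC)c3)[C@@H]2[C@](C)(CC[C@@]2(O[Si](CC)(CC)CC)C(C)C)C[C@@H]1O[Si](CC)(CC)CC | intermediate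
26 | (1R,4R,5S,6S,9S)-4,9-dihydroxydauc-8(14)-en-6-yl 4-hydroxy-3-methoxybenzoate (CNP0330487.1) | C=C1C[C@H](OC(=O)c2ccc(O)c(OC)c2)[C@@H]2[C@](C)(CC[C@@]2(O)C(C)C)C[C@@H]1O | target

**Step count and risks**

Total step count: 17. Longest linear sequence: 16 steps (steps 1–14, 16 and 17, from 1 to 26); step 15 is a one-step side branch.

Steps most likely to fail:

Step 10 (ring closure). Both alkenes may load the catalyst slowly, the enone because it is electron-poor and the C1 vinyl because it is neopentylic, so intermolecular coupling through the enone and catalyst decay could overtake cyclisation. The fallback sets out from 13: the allylic alcohol, whose alkene is electron-rich and unhindered, is cyclised with the same second-generation Grubbs catalyst in dilute CH2Cl2 to the bicyclic allylic alcohol F3, so that the ruthenium loads on the carbinol side and closes onto the C1 vinyl intramolecularly. Dess–Martin oxidation of F3 then gives the enone, and the route is rejoined at 15.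

Step 1 (tandem conjugate addition/aldol). The aluminium enolate may add sluggishly to the aldehyde, or the adduct may revert and equilibrate, eroding the anti selectivity at C6 and the facial selectivity at C5. The fallback sets out from 5: the enolate is silylated with Et3SiOTf and the triethylsilyl enol ether F1 is isolated. MeLi in THF at 0 °C then cleaves the Si–O bond to the lithium enolate F2, which keeps the enolate regiochemistry. Addition of 3 at −78 °C under kinetic control through a closed transition state should give the anti aldol, and the route is rejoined at 6.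

Step 11 (C9 oxygenation). The planar C9 radical may capture oxygen with poor facial selectivity, or be quenched by hydrogen before oxygenation, giving the saturated ketone. The fallback sets out from 15: 1,4-hydrosilylation with Et3SiH and RhCl(PPh3)3 (cat.) in benzene gives the regiodefined C8 triethylsilyl enol ether F4 (C8=C9). Dimethyldioxirane in acetone/CH2Cl2 at −78 → 0 °C should epoxidise its α face, away from the C1 methyl, to the silyloxy epoxide F5. F5 rearranges with silyl migration (Rubottom oxidation) to the α-silyloxy ketone, and the route is rejoined at 18, so step 12 is skipped.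

**Further compounds**

F1 | step 1 | triethyl{[(3S)-3-methyl-3-[1-(trimethylsilyl)ethenyl]cyclopent-1-en-1-yl]oxy}silane | C=C([Si](C)(C)C)[C@@]1(C)CCC(O[Si](CC)(CC)CC)=C1
F2 | step 1 | lithium (3S)-3-methyl-3-[1-(trimethylsilyl)ethenyl]cyclopent-1-en-1-olate | C=C([Si](C)(C)C)[C@@]1(C)CCC(O[Li])=C1
F3 | step 10 | (1R,4R,5S,6S)-6-[(4-methoxybenzyl)oxy]-4-(triethylsilyloxy)-14-nordauc-9-en-8-ol (C8 epimers) | C1=CC(O)C[C@H](OCc3ccc(OC)cc3)[C@@H]2[C@]1(C)CC[C@@]2(O[Si](CC)(CC)CC)C(C)C
F4 | step 11 | (1R,4R,5S,6S)-6-[(4-methoxybenzyl)oxy]-4,8-bis(triethylsilyloxy)-14-nordauc-8-ene | C1C=C(O[Si](CC)(CC)CC)C[C@H](OCc3ccc(OC)cc3)[C@@H]2[C@]1(C)CC[C@@]2(O[Si](CC)(CC)CC)C(C)C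
F5 | step 11 | 8α,9α-epoxide of F4 (8β-triethylsilyloxy) | CC[Si](CC)(CC)O[C@@]12C[C@H](OCc4ccc(OC)cc4)[C@@H]3[C@](C)(CC[C@@]3(O[Si](CC)(CC)CC)C(C)C)C[C@@H]1O2
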